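**Plan**

- Ring numbering: C1 (CMe2), C2–C4 (CH2), C5 (C–Me) and C6 (the epoxide carbons), C7–C8 (CH2), C9 (bears the carboxyl carbon), C10 (=CH), C11 (CHOBz). The enabling feature is that C4 of the 11-membered carbocycle is a methylene bonded to the methyl-bearing epoxide carbon C5. Removing the epoxide oxygen leaves an E-trisubstituted C5=C6 olefin with an sp3–sp2 junction at C4–C5, and C11–C1–C2–C3–C4 is the carbon chain of 2,2-dimethylpent-4-enal.
- Retrosynthetic cuts, in order: carboxylic acid to its 2-(trimethylsilyl)ethyl (TMSE) ester; epoxide oxygen; ring bond C4–C5 (alkylborane plus alkenyl iodide); benzoate; C8–C9 (alkylzinc plus α-iodoenoate); C9–I/C10–H; C10–C11 (alkynylation of the aldehyde).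
- Forward: TMSE propiolate is added to the aldehyde to make C11. Trans-hydroalumination/iodination gives the Z-iodoenoate. Negishi coupling attaches the C5–C8 iodoalkenyl chain, and benzoylation follows. The only ring is then closed at C4–C5, and epoxidation and ester cleavage finish the route.
- Stereochemistry: C11 comes from the catalyst-controlled alkynylation. The C9=C10 geometry (C8 cis to C11) comes from trans-hydroalumination and retentive coupling. The E C5=C6 geometry comes from syn-hydrozirconation and two retentive couplings. C5/C6 come from the D-fructose-derived Shi ketone.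

Key step: step 8

Remark: the ProPhenol antipode is the one that adds to the Re face of aldehyde 4 (to be fixed by MTPA-ester analysis of 5); C-numbers in the prose are the skeleton numbers of the plan, locants inside compound names are IUPAC locants.

**Route**

Step 1
Reactants: 1 propiolic acid; 2 2-(trimethylsilyl)ethanol
Product: 3 2-(trimethylsilyl)ethyl propiolate
Conditions: DCC, DMAP (cat.), CH2Cl2, −20 → 0 °C
Reagents that add atoms: none
Why: Steglich esterification of a small acid with a primary alcohol; the cold, DMAP-lean protocol should keep the electrophilic alkyne free of amine adducts.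

Step 2
Reactants: 3 2-(trimethylsilyl)ethyl propiolate; 4 2,2-dimethylpent-4-enal
Product: 5 2-(trimethylsilyl)ethyl (S)-4-hydroxy-5,5-dimethyloct-7-en-2-ynoate
Conditions: Me2Zn, ProPhenol ligand (20 mol%), Ph3P=O (40 mol%), toluene, 0–4 °C
Reagents that add atoms: none
Why: Zinc–ProPhenol-catalysed asymmetric alkynylation of a non-enolisable α-quaternary aldehyde; the chiral dinuclear zinc catalyst directs the propiolate to the Re face and so sets C11 (descriptor S here because the alkynyl group outranks the quaternary carbon).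

Step 3
Reactants: 5 2-(trimethylsilyl)ethyl (S)-4-hydroxy-5,5-dimethyloct-7-en-2-ynoate
Product: 7 2-(trimethylsilyl)ethyl (R,Z)-4-hydroxy-2-iodo-5,5-dimethylocta-2,7-dienoate, via cyclic alkenylaluminate 6 (not isolated)
Conditions: Red-Al, THF, −72 °C; then I2, THF, −72 → −10 °C; Rochelle salt work-up
Reagents that add atoms: iodine, II
Why: Alkoxide-directed trans-hydroalumination of a γ-hydroxy ynoate puts H on C10 and Al on C9 on opposite sides, and iodinolysis with retention gives the Z-iodide with iodine cis to the carbinol and the ester trans to it (no lactonisation); C11 is untouched and becomes R only through the changed CIP ranking.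

Step 4
Reactants: 8 pent-3-yn-1-ol
Product: 10 (E)-4-iodopent-3-en-1-ol, via alkenylzirconocene 9 (not isolated)
Conditions: Cp2Zr(H)Cl (2.5 equiv), THF, rt → 45 °C; then I2, 0 °C
Reagents that add atoms: iodine, II
Why: Hydrozirconation–iodination: the first equivalent caps the hydroxyl as a zirconium alkoxide, syn Zr–H addition with equilibration under excess hydride places zirconium on the less hindered methyl-bearing carbon, and iodinolysis with retention gives the E-2-iodoalkene.

Step 5
Reactants: 10 (E)-4-iodopent-3-en-1-ol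
Product: 11 (E)-2,5-diiodopent-2-ene
Conditions: I2, PPh3, imidazole, CH2Cl2, 0 °C → rt
Reagents that add atoms: iodine, II
Why: Appel-type iodination of a primary alcohol by SN2 displacement of the oxyphosphonium group; the alkenyl iodide is inert.

Step 6
Reactants: 7 2-(trimethylsilyl)ethyl (R,Z)-4-hydroxy-2-iodo-5,5-dimethylocta-2,7-dienoate; 11 (E)-2,5-diiodopent-2-ene
Product: 13 2-(trimethylsilyl)ethyl (R,E)-4-hydroxy-2-[(E)-4-iodopent-3-en-1-yl]-5,5-dimethylocta-2,7-dienoate, via alkylzinc iodide 12 (not isolated)
Conditions: 11, Zn dust, I2 (cat.), DMA, rt → 40 °C; then 7, PdCl2(dppf) (5 mol%), THF–DMA, 0 °C → rt (zinc reagent in excess)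
Reagents that add atoms: none
Why: Zinc dust inserts only into the primary C(sp3)–I bond, and Negishi coupling then joins C8 to C9 with retention so that C8 ends up cis to C11; the electron-poor α-iodoenoate should undergo oxidative addition faster than the unactivated iodoalkene of the reagent, and alkylzinc halides tolerate a free hydroxyl.

Step 7
Reactants: 13 2-(trimethylsilyl)ethyl (R,E)-4-hydroxy-2-[(E)-4-iodopent-3-en-1-yl]-5,5-dimethylocta-2,7-dienoate
Product: 14 2-(trimethylsilyl)ethyl (R,E)-4-(benzoyloxy)-2-[(E)-4-iodopent-3-en-1-yl]-5,5-dimethylocta-2,7-dienoate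
Conditions: BzCl, pyridine, DMAP (cat.), CH2Cl2, 0 °C → rt
Reagents that add atoms: benzoyl chloride, O=C(Cl)c1ccccc1
Why: DMAP-catalysed acylation of the hindered secondary allylic alcohol; the C11–O bond is not broken, so the configuration is kept.

Step 8
Reactants: 14 2-(trimethylsilyl)ethyl (R,E)-4-(benzoyloxy)-2-[(E)-4-iodopent-3-en-1-yl]-5,5-dimethylocta-2,7-dienoate
Product: 16 2-(trimethylsilyl)ethyl (1E,3R,8E)-3-(benzoyloxy)-4,4,8-trimethylcycloundeca-1,8-diene-1-carboxylate, via B-alkyl-9-BBN borane 15 (not isolated)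
Conditions: 9-BBN dimer, THF, 0 °C → rt; then syringe-pump addition to PdCl2(dppf) (20 mol%), AsPh3 (40 mol%), Cs2CO3, THF/DMF/H2O, rt → 45 °C, final 1–2 mM
Reagents that add atoms: none
Why: 9-BBN should add anti-Markovnikov only to the monosubstituted C3=C4 olefin, leaving the trisubstituted enoate, the iodoalkene and both esters alone; Pd(0) then inserts into the C5–I bond, the base-activated primary alkylborane transfers C4 to palladium, and reductive elimination forms C4–C5. This is an intramolecular B-alkyl Suzuki–Miyaura coupling, a reaction type with macrocyclisation precedent in terpenoid synthesis. The 11-membered carbocycle closes end-to-end by C(sp3)–C(sp2) reductive elimination from a 12-membered palladacycle, with the new bond and the C5=C6 olefin both inside the ring. No stereocentre is formed: C11 is carried through, and the E geometry of C5=C6 is inherited from the iodide because oxidative addition and reductive elimination are stereoretentive. The step needs ring closure to beat dimerisation and C–I insertion to beat ionisation of the allylic benzoate; slow addition at high dilution, the chain folding imposed by the C1 gem-dimethyl group and the ring-cis C9=C10 unit, and the hindered neopentylic position of the benzoate are expected to secure this.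

Step 9
Reactants: 16 2-(trimethylsilyl)ethyl (1E,3R,8E)-3-(benzoyloxy)-4,4,8-trimethylcycloundeca-1,8-diene-1-carboxylate
Product: 17 2-(trimethylsilyl)ethyl (1R,4E,6R,11R)-6-(benzoyloxy)-7,7,11-trimethyl-12-oxabicyclo[9.1.0]dodec-4-ene-4-carboxylate
Conditions: D-fructose-derived Shi ketone (30–50 mol%), Oxone, K2CO3, Bu4NHSO4, MeCN–DMM/aq. Na2B4O7–Na2EDTA (pH ≈ 10.5), 0 °C
Reagents that add atoms: potassium peroxymonosulfate (Oxone), [K+].[O-]S(=O)(=O)OO
Why: Shi asymmetric epoxidation: the electrophilic chiral dioxirane attacks only the electron-rich trisubstituted C5=C6 olefin (the enoate is inert) through the spiro transition state that gives R,R-epoxides from E-olefins, so syn oxygen transfer should set C5 and C6 as 5R,6R under catalyst control.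

Step 10
Reactants: 17 2-(trimethylsilyl)ethyl (1R,4E,6R,11R)-6-(benzoyloxy)-7,7,11-trimethyl-12-oxabicyclo[9.1.0]dodec-4-ene-4-carboxylate
Product: 18 (1R,4E,6R,11R)-6-(benzoyloxy)-7,7,11-trimethyl-12-oxabicyclo[9.1.0]dodec-4-ene-4-carboxylic acid (target)
Conditions: TBAF, THF, 0 °C → rt; pH 5 phosphate buffer work-up
Reagents that add atoms: none
Why: Fluoride attack on silicon triggers β-fragmentation of the 2-(trimethylsilyl)ethyl ester (loss of ethene and Me3SiF) under non-hydrolytic conditions that should leave benzoate and epoxide intact; the buffered work-up frees the acid without acid-catalysed epoxide opening.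

**Compound list**

1 | propiolic acid | C#CC(=O)O | starting material
2 | 2-(trimethylsilyl)ethanol | C[Si](C)(C)CCO | starting material
3 | 2-(trimethylsilyl)ethyl propiolate | C#CC(=O)OCC[Si](C)(C)C | intermediate
4 | 2,2-dimethylpent-4-enal | C=CCC(C)(C)C=O | starting material
5 | 2-(trimethylsilyl)ethyl (S)-4-hydroxy-5,5-dimethyloct-7-en-2-ynoate | C=CCC(C)(C)[C@H](O)C#CC(=O)OCC[Si](C)(C)C | intermediate
6 | sodium cyclic alkoxy(alkenyl)bis(2-methoxyethoxy)aluminate (O–Al–C9 five-membered ring, H on C10) | [Na+].C=CCC(C)(C)[C@@H]1O[Al-](OCCOC)(OCCOC)C(C(=O)OCC[Si](C)(C)C)=C1 | intermediate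
7 | 2-(trimethylsilyl)ethyl (R,Z)-4-hydroxy-2-iodo-5,5-dimethylocta-2,7-dienoate | C=CCC(C)(C)[C@H](O)/C=C(\I)C(=O)OCC[Si](C)(C)C | intermediate
8 | pent-3-yn-1-ol | CC#CCCO | starting material
9 | (E)-alkenylzirconocene chloride of pent-3-yn-1-ol, hydroxyl as zirconocene alkoxide (Cp drawn η1) | C/C(=C\CCO[Zr](Cl)(C1C=CC=C1)C1C=CC=C1)[Zr](Cl)(C1C=CC=C1)C1C=CC=C1 | intermediate
10 | (E)-4-iodopent-3-en-1-ol | C/C(I)=C\CCO | intermediate
11 | (E)-2,5-diiodopent-2-ene | C/C(I)=C\CCI | intermediate
12 | [(E)-4-iodopent-3-en-1-yl]zinc iodide | C/C(I)=C\CC[Zn]I | intermediate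
13 | 2-(trimethylsilyl)ethyl (R,E)-4-hydroxy-2-[(E)-4-iodopent-3-en-1-yl]-5,5-dimethylocta-2,7-dienoate | C=CCC(C)(C)[C@H](O)/C=C(/C(=O)OCC[Si](C)(C)C)\CC/C=C(\C)I | intermediate
14 | 2-(trimethylsilyl)ethyl (R,E)-4-(benzoyloxy)-2-[(E)-4-iodopent-3-en-1-yl]-5,5-dimethylocta-2,7-dienoate | C=CCC(C)(C)[C@H](OC(=O)c1ccccc1)/C=C(/C(=O)OCC[Si](C)(C)C)\CC/C=C(\C)I | intermediate
15 | 2-(trimethylsilyl)ethyl (R,E)-4-(benzoyloxy)-8-(9-borabicyclo[3.3.1]nonan-9-yl)-2-[(E)-4-iodopent-3-en-1-yl]-5,5-dimethyloct-2-enoate | C(CCC(C)(C)[C@H](OC(=O)c1ccccc1)/C=C(/C(=O)OCC[Si](C)(C)C)\CC/C=C(\C)I)B1C2CCCC1CCC2 | intermediate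
16 | 2-(trimethylsilyl)ethyl (1E,3R,8E)-3-(benzoyloxy)-4,4,8-trimethylcycloundeca-1,8-diene-1-carboxylate | CC1(C)CCC/C(C)=C/CC/C(C(=O)OCC[Si](C)(C)C)=C\[C@H]1OC(=O)c1ccccc1 | intermediate
17 | 2-(trimethylsilyl)ethyl (1R,4E,6R,11R)-6-(benzoyloxy)-7,7,11-trimethyl-12-oxabicyclo[9.1.0]dodec-4-ene-4-carboxylate | CC1(C)CCC[C@@]2(C)O[C@@H]2CC/C(C(=O)OCC[Si](C)(C)C)=C\[C@H]1OC(=O)c1ccccc1 | intermediate
18 | (1R,4E,6R,11R)-6-(benzoyloxy)-7,7,11-trimethyl-12-oxabicyclo[9.1.0]dodec-4-ene-4-carboxylic acid | CC1(C)CCC[C@@]2(C)O[C@@H]2CC/C(C(=O)O)=C\[C@H]1OC(=O)c1ccccc1 | target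

**Step count and risks**

Total steps: 10. Longest linear sequence: 8 steps (steps 1, 2, 3, 6, 7, 8, 9, 10); the two-step side branch (steps 4, 5) joins at step 6.

Step 8 (macrocyclisation). What may go wrong: intermolecular coupling, protodeboronation or β-hydride elimination may outrun closure of the strained 11-membered ring, and palladium(0) may ionise the allylic benzoate in the aqueous basic medium. The fallback sets out from 14 and closes the same bond under base-free conditions with a more reactive organometallic. Hydroboration as before (through 15) and oxidation with NaBO3·4H2O would give the primary alcohol 2-(trimethylsilyl)ethyl (R,E)-4-(benzoyloxy)-8-hydroxy-2-[(E)-4-iodopent-3-en-1-yl]-5,5-dimethyloct-2-enoate F1. Appel-type iodination (I2, PPh3, imidazole) would give the primary iodide F2. Zinc dust in DMA, which leaves the alkenyl iodide alone, would give the alkylzinc iodide F3. Slow addition of F3 to Pd2(dba)3/P(2-furyl)3 in THF–NMP would effect an intramolecular Negishi coupling and return to the route at 16.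

Step 6 (Negishi coupling). What may go wrong: palladium may insert into the alkenyl C–I bond of the zinc reagent or of the product in competition with the α-iodoenoate, giving oligomers, and the alkylzinc may be quenched by the free hydroxyl. The fallback sets out from 10 and masks the distal iodide as a vinylsilane. O-silylation (TMSCl, Et3N), iodine–lithium exchange (t-BuLi, Et2O, −78 °C), C-silylation with TMSCl and methanolysis of the O-silyl group would give (E)-4-(trimethylsilyl)pent-3-en-1-ol F4. Appel-type iodination would give (E)-(5-iodopent-2-en-2-yl)trimethylsilane F5, and zinc insertion would give the alkylzinc iodide F6. Negishi coupling of F6 with 7, now with a single alkenyl iodide in the flask, would give the vinylsilane alcohol F7, and benzoylation would give the vinylsilane benzoate F8. Iododesilylation with NIS (MeCN/ClCH2CN, 0 °C), with retention of geometry, would return to the route at 14.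

Step 9 (epoxidation). What may go wrong: facial selectivity may be poor if the conformational preference of the 11-membered ring for peripheral attack opposes the catalyst, and oxygen transfer to a transannularly shielded olefin may be slow. The fallback sets out from 16 and reverses the intrinsic facial bias of the ring. NBS in aqueous THF would place bromine on the exposed face and water on C5 from the opposite face, giving the (5R,6S)-bromohydrin F9 (5-hydroxy, 6-bromo). DBU in CH2Cl2 would then close the epoxide with inversion at C6, so that oxygen ends up on the face a direct oxidant does not reach, and the route is rejoined at 17.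

**Further compounds**

F1 | step 8 | 2-(trimethylsilyl)ethyl (R,E)-4-(benzoyloxy)-8-hydroxy-2-[(E)-4-iodopent-3-en-1-yl]-5,5-dimethyloct-2-enoate | OCCCC(C)(C)[C@H](OC(=O)c1ccccc1)/C=C(/C(=O)OCC[Si](C)(C)C)\CC/C=C(\C)I
F2 | step 8 | 2-(trimethylsilyl)ethyl (R,E)-4-(benzoyloxy)-8-iodo-2-[(E)-4-iodopent-3-en-1-yl]-5,5-dimethyloct-2-enoate | ICCCC(C)(C)[C@H](OC(=O)c1ccccc1)/C=C(/C(=O)OCC[Si](C)(C)C)\CC/C=C(\C)I
F3 | step 8 | alkylzinc iodide of F2 (zinc on the terminal C4 carbon) | I[Zn]CCCC(C)(C)[C@H](OC(=O)c1ccccc1)/C=C(/C(=O)OCC[Si](C)(C)C)\CC/C=C(\C)I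
F4 | step 6 | (E)-4-(trimethylsilyl)pent-3-en-1-ol | C/C(=C\CCO)[Si](C)(C)C
F5 | step 6 | (E)-(5-iodopent-2-en-2-yl)trimethylsilane | C/C(=C\CCI)[Si](C)(C)C
F6 | step 6 | [(E)-4-(trimethylsilyl)pent-3-en-1-yl]zinc iodide | C/C(=C\CC[Zn]I)[Si](C)(C)C
F7 | step 6 | 2-(trimethylsilyl)ethyl (R,E)-4-hydroxy-5,5-dimethyl-2-[(E)-4-(trimethylsilyl)pent-3-en-1-yl]octa-2,7-dienoate | C=CCC(C)(C)[C@H](O)/C=C(/C(=O)OCC[Si](C)(C)C)\CC/C=C(\C)[Si](C)(C)C
F8 | step 6 | 2-(trimethylsilyl)ethyl (R,E)-4-(benzoyloxy)-5,5-dimethyl-2-[(E)-4-(trimethylsilyl)pent-3-en-1-yl]octa-2,7-dienoate | C=CCC(C)(C)[C@H](OC(=O)c1ccccc1)/C=C(/C(=O)OCC[Si](C)(C)C)\CC/C=C(\C)[Si](C)(C)C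
F9 | step 9 | 2-(trimethylsilyl)ethyl (1E,3R,8R,9S)-3-(benzoyloxy)-9-bromo-8-hydroxy-4,4,8-trimethylcycloundec-1-ene-1-carboxylate | CC1(C)CCC[C@@](C)(O)[C@@H](Br)CC/C(C(=O)OCC[Si](C)(C)C)=C\[C@H]1OC(=O)c1ccccc1
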